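## The problem

The target is a para-depside with no stereocentre. Ring A, a 2,4-dihydroxy-6-pentylbenzoyl unit, is bound through an aryl ester to the 4-oxygen of ring B, 2,4-dihydroxy-6-propylbenzoic acid. Each ring is a 1,2,3,5-tetrasubstituted benzene in which a carbonyl-bearing carbon sits between an oxygen-bearing carbon and an alkyl-bearing carbon, so three neighbouring substituents must be placed on each ring without positional isomers. Ring B offers a carboxyl group, a chelated 2-OH and a free 4-OH; only the 4-OH may be acylated, and the carboxyl must finish free. The aryl ester is cleaved by hydroxide, alkoxides and strong Lewis acids, and the ortho,para-dihydroxybenzoic acid of ring B loses CO2 in hot acid. Every harsh operation therefore has to come before the ester exists, and the last step has to be neutral. Since nothing is stereogenic, all control is regiochemical. The feature that invites a short construction of ring B is the triad C2–O, C1–CO2H, C6–propyl with hydrogen at C5: C1 and C6 are adjacent, one carries an electrophile-derived carbon and the other a nucleophile-derived carbon, and the oxygen at C2 stands where it can steer a nucleophile to C6 of an aryne spanning C1 and C6.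

## Retrosynthesis

**Target 18 to tribenzyl depside 17.** Only three O–benzyl bonds are added in the retrosynthetic sense: the ring B carboxyl becomes a benzyl ester and the two ring A phenols become benzyl ethers. Benzyl is chosen over methyl or silyl because hydrogenolysis is neutral and leaves the aryl ester and the decarboxylation-prone acid alone. The forward reaction only has to remove three benzyl groups in one operation.

**17 to acid 15 (used as acyl chloride 16) and phenol 10.** The ester C(=O)–O bond is cut. This is preferred over opening ring A on the ester or cutting the aryl–carbonyl bond, because both partners are then stable, fully aromatic compounds. The forward step must acylate the 4-OH of 10 and not the 2-OH. The 2-OH is locked in a hydrogen bond to the benzyl ester carbonyl, which lowers both its acidity and its nucleophilicity.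

**10 to acid 9 to dimethyl ether 8.** The benzyl ester O–CH2 bond and the two O–methyl bonds are disconnected. Methyl ethers are the only common phenol protection that survives an aryllithium, an aryne and a Grignard reagent, and they are cleaved here while no depside ester is present. The forward steps ask for a demethylation that does not decarboxylate 9 and for alkylation of the carboxylate without touching the phenols.

**8 to bromofluoroarene 2, propylmagnesium bromide 3 and carbon dioxide 4.** This is the key disconnection: the C6–propyl bond and the C1–carboxyl bond of ring B are cut together across an aryne 6, reached from 2 through aryllithium 5 and carried forward through aryl Grignard 7. A stepwise alternative, directed metalation of a 3,5-dimethoxyalkylbenzene, would carboxylate between the two methoxy groups, which is the wrong carbon. The aryne route instead takes both substituents from bulk reagents and places them by the polarisation that the neighbouring methoxy group imposes. The precursor 2 has neither chain nor carboxyl. The forward reaction must form the aryne at one defined position and add propyl at the carbon remote from the methoxy group.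

**2 to 1-fluoro-3,5-dimethoxybenzene 1.** The C–Br bond is cut. Bromination of 1 is directed by the two methoxy groups to the position between fluorine and methoxy, which is exactly where a bromine is needed for exchange next to the fluoride leaving group.

**15 to aldehyde 14 to aldehyde 13 to olivetol 11.** In ring A the chain is bought with the arene, so only the carboxyl carbon has to be added. It is introduced as a formyl group (through iminium salt 12) at the position between the chain and a hydroxyl. The phenols are then benzylated and the aldehyde is oxidised. The forward steps are three standard operations.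

## Roads not taken

**Alternative 1:** The cut lies inside ring A. Opening the bond between ring A C1 and C6 unfolds the ring into a linear triketo chain already esterified to O4 of ring B: benzyl 2-hydroxy-6-propyl-4-[(3,5,7-trioxododecanoyl)oxy]benzoate A1. In the forward key step, mild base and then acid would let chain C2 attack the C7 ketone in an intramolecular aldol condensation. Dehydration and enolisation would give the benzyl ester of the target, A2, one hydrogenolysis from the end.
- Merits: ring A needs no protecting group, its oxygen pattern and pentyl chain come from the chain itself, and on the ring A side this road is shorter than the chosen one.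
- Weak points: A1 is an aryl ester of a β-keto acid and therefore an activated ester. The enolates needed for the aldol can instead expel the phenoxide, either by attack of the C5 enol oxygen on C1 (a 4-hydroxy-2-pyrone) or by Claisen attack of C6 on C1 (an acylphloroglucinol). Both paths destroy the depside bond and are faster with an aryloxide leaving group than with an alkyl ester. A1 must also be made by acylating 10 with a masked triketo acid, so ring B is not solved and a multi-step chain synthesis is added.
- Comparison: the chosen plan spends three steps on ring A, but forms the ester from two robust aromatic partners and uses no enolate chemistry once the aryl ester exists.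

**Alternative 2:** The cut opens ring B at C1–C6 and C2–C3. Dibenzyl malonate A3 and (E)-hept-3-en-2-one A4, with a benzyloxide base, would undergo conjugate addition and Claisen closure to racemic benzyl trans-4-hydroxy-2-oxo-6-propylcyclohex-3-ene-1-carboxylate A5. Its enol oxygen would be acylated by 16 and the ring dehydrogenated at the end. The two stereocentres of A5 vanish on aromatisation, so the racemate suffices.
- Merits: the materials are very cheap, the carboxyl arrives as the benzyl ester, and there is no organometallic step, no ether cleavage and no free acid 9. As a way to the ring B carbon skeleton it is shorter than steps 1 to 4 of the chosen plan, and in that respect it is better.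
- Weak points: a cyclic 1,3-dione offers two enol oxygens and a nucleophilic C3, and acyl migration from oxygen to carbon is well known for such enol esters under nucleophilic catalysis. The enol ester is a vinylogous anhydride. The late aromatisation needs a halogenating or quinone oxidant in the presence of that labile ester, three benzyl groups and the electron-rich ring A, which can itself be halogenated.
- Comparison: if the order is reversed (aromatise first, acylate second), this road is simply another preparation of 10. The chosen plan sets against it that every ring B intermediate is aromatic, the substitution pattern is fixed by aryne regiochemistry, the acylation site is fixed by chelation in 10, and no oxidation follows ester formation.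

**Alternative 3:** Both bonds at the depside carbonyl carbon are cut. The aryl iodide 1,5-bis(benzyloxy)-2-iodo-3-pentylbenzene A6, carbon monoxide A7 and phenol 10 would be joined by Pd(OAc)2 with a wide-bite-angle bisphosphine and an amine base. The product A8 is identical in structure with 17.
- Merits: ring A would need only benzylation and iodination, with no formylation, oxidation or acid chloride. This is a real saving of about two operations, and the road is fully convergent.
- Weak points: A6 is electron-rich and flanked on both sides, so oxidative addition to zerovalent palladium is slow. The crowded acylpalladium must be captured by a weakly nucleophilic phenol that carries a second hydroxyl. Hydrodehalogenation is the usual competitor in such cases, and pressurised carbon monoxide is needed.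
- Comparison: this road needs the same ring B partner 10, so it is compatible with the aryne construction and could replace steps 5 to 8 if it worked. The chosen plan accepts the longer ring A sequence in return for an ester-forming step of a classical, dependable type.

Key step: step 2

Remark on the chemistry: propylmagnesium bromide 3 is taken as the commercial THF solution, so no separate Grignard preparation from 1-bromopropane is counted.

## Route

Step 1
Reactants: 1 1-fluoro-3,5-dimethoxybenzene
Product: 2 2-bromo-1-fluoro-3,5-dimethoxybenzene
Conditions: NBS (1.0 equiv), MeCN, 0 °C → rt
Reagents that add atoms: N-bromosuccinimide, O=C1CCC(=O)N1Br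
Why: Electrophilic aromatic bromination; each of the two equivalent positions between F and OMe is para to one methoxy and ortho to the other and is less crowded than the position between the two methoxy groups, so monobromination there is expected, as with other 5-substituted 1,3-dimethoxybenzenes.

Step 2
Reactants: 2 2-bromo-1-fluoro-3,5-dimethoxybenzene; 3 propylmagnesium bromide; 4 carbon dioxide
Product: 8 2,4-dimethoxy-6-propylbenzoic acid, via 2-fluoro-4,6-dimethoxyphenyllithium 5 (not isolated), via 3,5-dimethoxybenzyne 6 (not isolated), via 2,4-dimethoxy-6-propylphenylmagnesium bromide 7 (not isolated)
Conditions: n-BuLi (1.0 equiv), THF, −78 °C; then 3 (3 equiv), −78 °C → rt; then CO2 (gas), 0 °C → rt; aq. HCl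
Reagents that add atoms: none
Why: Bromine–lithium exchange on 2 is fast at −78 °C and gives 5, in which lithium sits between fluorine and methoxy and which is stable at that temperature. On warming, 5 loses LiF to give aryne 6, whose strained bond joins the former C–Br and C–F carbons, that is ring B C1 and C6. The methoxy group on the carbon next to the aryne (ring B C2) withdraws σ-electron density and distorts the triple bond, so the remote carbon C6 is the more electrophilic; propyl enters there and the metal ends on C1, where the methoxy oxygen also coordinates it. The second methoxy group and the hydrogen at C5 exert only a weak bias compared with this ortho effect, so a single regioisomer 7 is expected. Carbon dioxide then inserts into the C–Mg bond of 7 and makes the C1–carboxyl bond, the C6–propyl bond having been made in the addition. The closest known reaction type is the carbometalation of 3-alkoxyarynes by alkyllithium or Grignard reagents followed by carbonation, the established entry to 6-alkylsalicylic acids. No ring closes and no stereocentre forms. One equivalent of n-BuLi and an excess of 3 keep butyl from competing with propyl and keep 5 from adding to 6.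

Step 3
Reactants: 8 2,4-dimethoxy-6-propylbenzoic acid
Product: 9 2,4-dihydroxy-6-propylbenzoic acid
Conditions: BBr3 (4 equiv), CH2Cl2, −78 °C → rt; ice-water quench at 0 °C
Reagents that add atoms: none
Why: Lewis-acid cleavage of aryl methyl ethers with BBr3; the ortho ether is cleaved quickly through chelation to the carboxyl and the para ether on warming, and a cold quench keeps the dihydroxy acid from decarboxylating.

Step 4
Reactants: 9 2,4-dihydroxy-6-propylbenzoic acid
Product: 10 benzyl 2,4-dihydroxy-6-propylbenzoate
Conditions: BnBr (1.05 equiv), KHCO3 (1.1 equiv), DMF, rt
Reagents that add atoms: benzyl bromide, BrCc1ccccc1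
Why: SN2 O-alkylation of a carboxylate; bicarbonate deprotonates only the carboxylic acid, so the phenols stay free, as in the standard preparation of benzyl esters of 2,4-dihydroxybenzoic acids.

Step 5
Reactants: 11 5-pentylbenzene-1,3-diol (olivetol)
Product: 13 2,4-dihydroxy-6-pentylbenzaldehyde, via (2,4-dihydroxy-6-pentylbenzylidene)dimethyliminium chloride 12 (not isolated)
Conditions: POCl3 (1.2 equiv), DMF, 0 °C → rt; then ice-water, 50 °C
Reagents that add atoms: N,N-dimethylformamide, CN(C)C=O; water, O
Why: Vilsmeier–Haack formylation; the chloroiminium ion attacks the position ortho to the chain and para to one hydroxyl, which is less hindered than the position between the two hydroxyls, and hydrolysis of 12 releases the aldehyde, as known for orcinol and its homologues.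

Step 6
Reactants: 13 2,4-dihydroxy-6-pentylbenzaldehyde
Product: 14 2,4-bis(benzyloxy)-6-pentylbenzaldehyde
Conditions: BnBr (2.4 equiv), K2CO3, DMF, 60 °C
Reagents that add atoms: benzyl bromide, BrCc1ccccc1
Why: Williamson ether synthesis; carbonate in warm DMF alkylates both phenols, the chelated 2-OH included, and the aldehyde is inert.

Step 7
Reactants: 14 2,4-bis(benzyloxy)-6-pentylbenzaldehyde
Product: 15 2,4-bis(benzyloxy)-6-pentylbenzoic acid
Conditions: NaClO2, NaH2PO4, 2-methyl-2-butene (excess), t-BuOH/THF/H2O, 0 °C → rt
Reagents that add atoms: sodium chlorite, [Na+].[O-]Cl=O
Why: Pinnick oxidation; chlorous acid converts the hindered aryl aldehyde to the acid without touching the benzyl ethers, and excess 2-methyl-2-butene removes hypochlorous acid before it can chlorinate the electron-rich ring.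

Step 8
Reactants: 15 2,4-bis(benzyloxy)-6-pentylbenzoic acid; 10 benzyl 2,4-dihydroxy-6-propylbenzoate
Product: 17 benzyl 4-{[2,4-bis(benzyloxy)-6-pentylbenzoyl]oxy}-2-hydroxy-6-propylbenzoate, via 2,4-bis(benzyloxy)-6-pentylbenzoyl chloride 16 (not isolated)
Conditions: (COCl)2, DMF (cat.), CH2Cl2, 0 °C → rt, evaporate; then 10 (1.0 equiv), Et3N, DMAP (cat.), CH2Cl2, 0 °C → rt
Reagents that add atoms: none
Why: Acyl chloride formation with oxalyl chloride and catalytic DMF, then DMAP-catalysed O-acylation of a phenol; the 2-OH of 10 is hydrogen-bonded to the ester carbonyl and is much less acidic and nucleophilic than the 4-OH, so one equivalent of 16 should acylate O4 only.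

Step 9
Reactants: 17 benzyl 4-{[2,4-bis(benzyloxy)-6-pentylbenzoyl]oxy}-2-hydroxy-6-propylbenzoate
Product: 18 4-[(2,4-dihydroxy-6-pentylbenzoyl)oxy]-2-hydroxy-6-propylbenzoic acid
Conditions: H2 (1 atm), 10% Pd/C, EtOAc, rt
Reagents that add atoms: none
Why: Catalytic hydrogenolysis of two benzyl ethers and one benzyl ester under neutral conditions; the aryl ester, the phenols and the free acid are untouched, and no stereocentre is involved.

## Compound list

1 | 1-fluoro-3,5-dimethoxybenzene | COc1cc(F)cc(OC)c1 | starting material
2 | 2-bromo-1-fluoro-3,5-dimethoxybenzene | COc1cc(OC)c(Br)c(F)c1 | intermediate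
3 | propylmagnesium bromide | CCC[Mg]Br | starting material
4 | carbon dioxide | O=C=O | starting material
5 | 2-fluoro-4,6-dimethoxyphenyllithium | [Li]c1c(F)cc(OC)cc1OC | intermediate
6 | 3,5-dimethoxybenzyne | COC1=CC(OC)=CC#C1 | intermediate
7 | 2,4-dimethoxy-6-propylphenylmagnesium bromide | CCCc1cc(OC)cc(OC)c1[Mg]Br | intermediate
8 | 2,4-dimethoxy-6-propylbenzoic acid | CCCc1cc(OC)cc(OC)c1C(=O)O | intermediate
9 | 2,4-dihydroxy-6-propylbenzoic acid | CCCc1cc(O)cc(O)c1C(=O)O | intermediate
10 | benzyl 2,4-dihydroxy-6-propylbenzoate | CCCc1cc(O)cc(O)c1C(=O)OCc1ccccc1 | intermediate
11 | 5-pentylbenzene-1,3-diol (olivetol) | CCCCCc1cc(O)cc(O)c1 | starting material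
12 | (2,4-dihydroxy-6-pentylbenzylidene)dimethyliminium chloride | CCCCCc1cc(O)cc(O)c1C=[N+](C)C.[Cl-] | intermediate
13 | 2,4-dihydroxy-6-pentylbenzaldehyde | CCCCCc1cc(O)cc(O)c1C=O | intermediate
14 | 2,4-bis(benzyloxy)-6-pentylbenzaldehyde | CCCCCc1cc(OCc2ccccc2)cc(OCc2ccccc2)c1C=O | intermediate
15 | 2,4-bis(benzyloxy)-6-pentylbenzoic acid | CCCCCc1cc(OCc2ccccc2)cc(OCc2ccccc2)c1C(=O)O | intermediate
16 | 2,4-bis(benzyloxy)-6-pentylbenzoyl chloride | CCCCCc1cc(OCc2ccccc2)cc(OCc2ccccc2)c1C(=O)Cl | intermediate
17 | benzyl 4-{[2,4-bis(benzyloxy)-6-pentylbenzoyl]oxy}-2-hydroxy-6-propylbenzoate | CCCCCc1cc(OCc2ccccc2)cc(OCc2ccccc2)c1C(=O)Oc1cc(O)c(C(=O)OCc2ccccc2)c(CCC)c1 | intermediate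
18 | 4-[(2,4-dihydroxy-6-pentylbenzoyl)oxy]-2-hydroxy-6-propylbenzoic acid | CCCCCc1cc(O)cc(O)c1C(=O)Oc1cc(O)c(C(=O)O)c(CCC)c1 | target

## Step count and risks

Total step count: 9. Longest linear sequence: 6 steps (steps 1, 2, 3, 4, 8, 9); the ring A branch (steps 5, 6, 7) joins at step 8.

**Step 2 (key step).** The likeliest failure is poor partitioning of the aryne: addition of 5 to 6 in place of the propyl reagent, butyl transfer if any n-BuLi is left, or protonation of 7 before carboxylation. If lithium is exchanged for magnesium before fluoride is lost, aryne release would also be delayed and need gentle heating. The fallback sets out from 2 and returns at 8 without an aryne. Bromine–lithium exchange of 2 at −78 °C and carboxylation at that temperature, before LiF is lost, should give 2-fluoro-4,6-dimethoxybenzoic acid F1. Excess propylmagnesium bromide 3 in THF should then displace the fluorine ortho to the magnesium carboxylate by addition–elimination, giving 8. This is the known carboxylate-directed substitution of unprotected ortho-fluorobenzoic acids by Grignard reagents, in which fluoride leaves more readily than methoxide.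

**Step 3.** Protodecarboxylation during the ether cleavage or the acidic quench, or incomplete cleavage of the para ether, would lower the return of 9. The fallback sets out from 8 and returns at 9 while keeping the carboxyl masked through the Lewis-acid step. Methylation (MeI, K2CO3, DMF) should give methyl 2,4-dimethoxy-6-propylbenzoate F2. BBr3 should then give methyl 2,4-dihydroxy-6-propylbenzoate F3, which cannot decarboxylate. Hydrolysis with aqueous KOH and cold acidification should deliver 9.

**Step 5.** Attack at the position between the two hydroxyls, or double formylation, would erode positional selectivity. The fallback sets out from 11 and returns at 15, bypassing steps 5 to 7. Benzylation (BnBr, K2CO3) should give 1,3-bis(benzyloxy)-5-pentylbenzene F4. NBS should brominate para to one ether and ortho to the chain to give 1,5-bis(benzyloxy)-2-bromo-3-pentylbenzene F5. Bromine–lithium exchange at −78 °C with n-BuLi and carboxylation with CO2 should then give 15.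

**Step 8.** Acylation by the doubly ortho-substituted acyl chloride may be sluggish, the ortho benzyl ether may be lost during chlorination, or the chelated hydroxyl may be over-acylated. The fallback sets out from 15 and 10 and returns at 17 without an acyl chloride or a base. Trifluoroacetic anhydride in toluene should convert 15 into 2,4-bis(benzyloxy)-6-pentylbenzoic trifluoroacetic anhydride F6. Its ionisation to a stabilised acylium ion is a known way to esterify hindered 2,6-disubstituted benzoic acids with phenols, and under these non-basic conditions the chelated 2-OH of 10 is not activated.

## Further compounds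

F1 | step 2 | 2-fluoro-4,6-dimethoxybenzoic acid | COc1cc(F)c(C(=O)O)c(OC)c1
F2 | step 3 | methyl 2,4-dimethoxy-6-propylbenzoate | CCCc1cc(OC)cc(OC)c1C(=O)OC
F3 | step 3 | methyl 2,4-dihydroxy-6-propylbenzoate | CCCc1cc(O)cc(O)c1C(=O)OC
F4 | step 5 | 1,3-bis(benzyloxy)-5-pentylbenzene | CCCCCc1cc(OCc2ccccc2)cc(OCc2ccccc2)c1
F5 | step 5 | 1,5-bis(benzyloxy)-2-bromo-3-pentylbenzene | CCCCCc1cc(OCc2ccccc2)cc(OCc2ccccc2)c1Br
F6 | step 8 | 2,4-bis(benzyloxy)-6-pentylbenzoic trifluoroacetic anhydride | CCCCCc1cc(OCc2ccccc2)cc(OCc2ccccc2)c1C(=O)OC(=O)C(F)(F)F
A1 | alternative 1 | benzyl 2-hydroxy-6-propyl-4-[(3,5,7-trioxododecanoyl)oxy]benzoate | CCCCCC(=O)CC(=O)CC(=O)CC(=O)Oc1cc(O)c(C(=O)OCc2ccccc2)c(CCC)c1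
A2 | alternative 1 | benzyl 4-[(2,4-dihydroxy-6-pentylbenzoyl)oxy]-2-hydroxy-6-propylbenzoate | CCCCCc1cc(O)cc(O)c1C(=O)Oc1cc(O)c(C(=O)OCc2ccccc2)c(CCC)c1
A3 | alternative 2 | dibenzyl malonate | O=C(CC(=O)OCc1ccccc1)OCc1ccccc1
A4 | alternative 2 | (E)-hept-3-en-2-one | CCC/C=C/C(C)=O
A5 | alternative 2 | benzyl trans-4-hydroxy-2-oxo-6-propylcyclohex-3-ene-1-carboxylate (racemic, one enantiomer drawn) | CCC[C@@H]1CC(O)=CC(=O)[C@H]1C(=O)OCc1ccccc1
A6 | alternative 3 | 1,5-bis(benzyloxy)-2-iodo-3-pentylbenzene | CCCCCc1cc(OCc2ccccc2)cc(OCc2ccccc2)c1I
A7 | alternative 3 | carbon monoxide | [C-]#[O+]
A8 | alternative 3 | benzyl 4-{[2,4-bis(benzyloxy)-6-pentylbenzoyl]oxy}-2-hydroxy-6-propylbenzoate | CCCCCc1cc(OCc2ccccc2)cc(OCc2ccccc2)c1C(=O)Oc1cc(O)c(C(=O)OCc2ccccc2)c(CCC)c1
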